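The solid substrate leaves at almost the same rate in two runs with different charges: the dusk run, with 0.61 M, lost 15.0 mM/h over its first 12.0 h, and the summer run, with 0.41 M, lost 15.4 mM/h over its first 20.0 h.

the same everywhere: gas phase 84 mM (held)
- dusk: solid substrate 0.61 M; the very flask that is asked about, followed so far
- summer: solid substrate 0.41 M; run made earlier
- flask: solid substrate 0.61 M; time 40 h

- dusk (time / h: target / %, solid substrate / %): 1.00: 2.1, 96.7; 2.00: 3.4, 95.2; 3.00: 5.3, 92.5; 6.00: 9.8, 85.7; 12.0: 24.9, 70.4
- summer (time / h: target / %, solid substrate / %): 2.50: 4.4, 91.0; 8.00: 23.2, 70.4; 12.0: 35.3, 54.7; 20.0: 58.5, 24.9; 30.0: 84.1, 0.5

(each reading ± 1 percentage point)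

- solid, in amounts per volume of the solution: solid substrate
- the numbers in the tables scatter with a standard deviation of 1 percentage point
- at the start none of the gas phase is in solution
- at the start none of the solid substrate is in solution

- target at 40 h, in percent of the solid substrate charged
- the change that raises the amount of target at 40 h, in percent of the solid substrate charged most ("none" if none brings more than 2 percentage points) (eta / delta / theta / alpha / none)
- amount of target at 40 h, in percent of the solid substrate charged, after eta

- eta: doubling the transfer coefficient of the gas phase, all else as stated
- delta: doubling the solubility of the solid substrate, all else as stated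
- theta: doubling the dissolution coefficient of the solid substrate, all else as stated
- alpha: doubling the saturation concentration of gas phase, all else as stated

A rate that ignores the charge is zero order, as you expect of a solid feeding a solution that stays well below its solubility. Call what dissolves starting material. It does not seem to pile up: target is 84.1 % of the solid lost at 12.0 h in dusk and 84.5 % at 30.0 h in summer, two quite different stages. So I treat what follows dissolution as quick, take dissolution as the rate-limiting step, and read the remainder as side product.

At the mean rate of 15.2 mM/h, the asked flask's 0.61 M takes 40.1 h to dissolve. This clearing time, charge over dissolution rate, is close to the asked 40 h, so I reckon that nearly all of the flask's solid has dissolved by then, which gives 84.4 % target. I assume gas transfer is quick, with [dissolved gas] near 84 mM, so I expect eta to change clearing time and share little and to give about 84.4 % again. Theta and delta should shorten the clearing time, and I expect little gain from that, with nearly all reckoned as dissolved already. Alpha raises [dissolved gas], which should favour target over side product, so I choose alpha.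

The forecast, reasoning from “gas transfer limiting the reaction”, gives 76 %, alpha, and 90 % after eta.

The flask gives 83.1 %; the best change is alpha, adding 8.3 percentage points, while eta adds 0.31 points and reaches 83.4 %.

    gas phase ⇌ dissolved gas, rate k1*(csat - [dissolved gas]) (kL = 0.00120 /s)
    starting material + dissolved gas → target (k = 0.00370 /M/s)
    starting material → side product (k = 5.70 × 10⁻⁵ /s)
    solid substrate ⇌ starting material, rate k4*(cs4 - [starting material]) while solid is left; crystals form when [starting material] > cs4 (solubility = 0.250 M, k = 1.80 × 10⁻⁵ /s)

The flask's solid substrate stands at 0 % at 40.0 h. The neighbouring flask, charged with 1.5 M of solid substrate, has a reckoned clearing time of 98.5 h at the same rate, longer than the 40 h it runs. So I reckon that 40.6 % of its charge has dissolved, and the same share gives 34.3 % target. That flask gives 33.9 % target, with 60 % of its charge still there, solid or dissolved.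

(The earlier runs and the new flask were generated by integration with constants of no real substance, and the scatter is random.)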